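## The problem

The target is a 14-membered cembrane carbocycle (C1–C14) bridged between C1 and C3 by a δ-lactone (O–C3–C2–C1–C15–C16, methyl C17 on C15). On the six-membered ring the two macrocycle bonds at C1 and C3 are cis and the C15 methyl is trans to the C1 branch, so all three substituents can sit equatorial. Seven stereocentres must be set: C1, C3 and C15 on the lactone, the C4 tertiary carbinol, the trans-(11S,12S)-epoxide and the C8 tertiary allylic hydroperoxide. C1 can control C15 (1,2-trans, epimerisable once C16 is a carbonyl) and C3 (1,3-cis, thermodynamic), and C3 can control C4 through chelation of its ring oxygen. The epoxide and C8 are remote from these centres and need reagent control or the conformation of the closed ring. The O–O bond will not survive reductants, phosphines, low-valent metals or strong base, the trisubstituted epoxide will not survive Brønsted or Lewis acid, and the lactone will not survive organometallic reagents; the hydroperoxide must therefore come last and the epoxide late. The E-6,7-alkene beside the C8 hydroperoxide is the product pattern of a singlet-oxygen ene reaction on an E-7,8-alkene. The feature that opens the key step is that O–C3–C2–C1–C15–C16 is the adduct of a 1-oxadiene (O=C3–C2=C1) and an enol ether (C15=C16): the activating ester becomes C4, the acetal carbon becomes the lactone carbonyl C16, and C1 and C15 are formed in the bond-making event.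

## Retrosynthesis

**26 to 25.** The C8–O bond is cut last. A suprafacial ene reaction of singlet oxygen on the E-7,8-alkene of 25 delivers the hydroperoxide and moves the alkene to C6–C7 in one operation, after every metal and reductant has been used. Perhydrolysis of a C8 alcohol or halide would pass through an allyl cation and acid, which the epoxide excludes. The forward step must abstract a C6 hydrogen, not a C19 one, and attack the correct face.

**25 to 23 (through 24).** The ring is opened at C8–C9, between the alkene carbon and its allylic methylene. The forward reaction is a B-alkyl Suzuki–Miyaura closure of alkylborane 24 onto the C8 alkenyl iodide, with 24 made by hydroboration of the vinyl epoxide 23. Cutting C9–C10 by sulfone-activated alkylation at C9 was weighed: reductive removal of a sulfonyl group from C9 passes through a 7,8,9-allyl species with two secondary termini, so the alkene could settle at C8–C9, and the carbanion would be formed beside an enolisable lactone. The cross-coupling fixes both position and E geometry, because the alkenyl iodide is made beforehand and couples with retention. It asks for a hydroboration that spares epoxide and lactone and for high dilution.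

**23 to 20 (through 22 and 21).** C9 is a one-carbon unit added by Wittig methylenation of epoxy aldehyde 22, which comes from epoxy alcohol 21. The epoxide C–O bonds are then cut to give allylic alcohol 20. A Sharpless epoxidation of this geraniol-type alcohol sets C11 and C12 by reagent control, which is why C10 is kept as CH2OH up to this point. An undirected epoxidation after ring closure would have to tell the 7,8- from the 11,12-alkene and choose a face unaided.

**20 to 18 (through 19).** The lactone carbonyl C16 is taken back to the ethyl acetal of 18; silyl ether 19 is the oxidation product. Holding C16 as an acetal through the organomagnesium steps removes the one electrophile that would compete with C4. The oxidation needs aqueous acid and so precedes the epoxide.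

**18 to 16.** The C8–I bond is cut to the 2-alkyne of 16. syn-Hydrozirconation and iodinolysis give the E-iodoalkene with the metal on the methyl-bearing carbon.

**16 to 12 and 13 (through 15 and 14).** C4 is cut twice. The C4–CH3 bond comes from MeMgBr adding to ketone 15 under chelation by the C3 ring oxygen. The C4–C5 bond comes from Weinreb amide 12 and the Grignard reagent 14, made from bromide 13. The reverse order (methyl ketone, then chain nucleophile) would give the C4 epimer under chelation.

**12 to 9 (through 11 and 10).** Amidation and silylation are functional-group changes. The real simplification is removal of the C2 and C3 hydrogens: conjugate reduction of the 2-alkoxyacrylate of 9 gives 10, whose C3 centre is α to the ester and equilibrates to the all-equatorial isomer the target needs.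

**9 to 7 and 8.** The dihydropyran is cut at C1–C15 and O–C16 into keto ester 7 and enol ether 8. This removes one ring and three stereocentres and leaves two achiral partners; the forward reaction must be enantiofacially selective and endo.

**7 to 1 and 4.** The C1=C2 alkene of 7 is a Wittig disconnection to aldehyde 3 and ylide 6. Aldehyde 3 comes from geranyl acetate 1 by terminal epoxidation (2) and cleavage. Ylide 6 comes from methyl bromopyruvate 4 through salt 5. The E-11,12-alkene and the C10 oxygen are bought with the starting material.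

## Roads not taken

**Alternative 1:** The cut is C1–C2. A 16-membered allyl vinyl ether A1, made by methylenating the corresponding ring ester with Cp2TiMe2 (tetravalent titanium), would undergo Claisen rearrangement to the 14-membered C3 ketone A2 with an isopropenyl group on C1.
- Merits: closing a 16-membered ester is easier than any C–C macrocyclisation, the ring contraction needs only heat, and the epoxide and silyl ether are inert to it. In ring formation this road is better than the chosen one.
- Weak points: C1 depends on the alkene geometry and on a chair-versus-boat choice in a macrocyclic transition state. C15 must then be made from the isopropenyl group with weak 1,2-induction, the C3 ketone must be reduced selectively, and the lactone is still to be closed. The acid-labile enol ether sits beside the epoxide.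
- Comparison: the chosen plan pays for a harder ring closure with catalytic absolute control of C1 and C15, thermodynamic control of C3, and a lactone that arrives at the right oxidation level.

**Alternative 2:** The cut is the C3–O lactone bond. The carboxylate of the macrocyclic 3,4:11,12-bis-epoxy acid A3 would open the 3,4-epoxide at C3 with inversion, closing the δ-lactone and freeing the C4 hydroxyl in A4, which is the same compound as 25.
- Merits: one step sets C3 and C4 and builds the lactone; if it worked the endgame would be shorter than the chosen one.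
- Weak points: the carbocycle with C1 and C15 must be made first by other means. The two trisubstituted epoxides must be introduced face-selectively on a macrocycle and then told apart. Acid activation steers a carboxylate to the tertiary C4, not C3, and without acid a carboxylate opens epoxides slowly.
- Comparison: both roads meet at 25. The chosen plan sets C3 and C4 before ring closure by equilibration and chelation, and sets the single epoxide by a directed, reagent-controlled reaction.

**Alternative 3:** The cut is C5–C6. The C6 allyl sulfone anion of the seco compound A5 would open the 2,2-disubstituted 4,5-epoxide at its methylene, closing the ring to the C6 sulfone A6 and freeing the C4 alkoxide.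
- Merits: the C6–C13 chain maps onto an (E,E)-farnesyl unit with both alkenes in place. The sulfone sits on a prenyl-type carbon, so its reductive removal is regiochemically clean — better than any C9 sulfone and equal to the cross-coupling in fixing the alkene. Attack at an unhindered epoxide methylene is reliable.
- Weak points: the lactone stereocentres are not addressed and need their own solution. Without a C10 hydroxyl, the 11,12-epoxide must be made by undirected selection between two trisubstituted alkenes. The carbanion is formed beside the lactone α-hydrogen, and the sulfone must be removed reductively in the presence of epoxide and lactone.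
- Comparison: its ring closure uses simpler reagents than palladium. The chosen plan sets against it the hydroxyl-directed epoxidation, no strong base near the lactone, and no sulfone to remove.

Key step: step 5

Assumption 1: commercial ethyl 1-propenyl ether is an E/Z mixture; the E isomer 8 (enriched by fractional distillation) is taken as the reacting partner, and a C15 epimer from residual Z isomer would be corrected by base equilibration of lactone 19, where the target configuration is equatorial.

Assumption 2: the (R,R) ligand is chosen from the square-planar chelate model for copper bis(oxazoline) complexes of 1,2-dicarbonyl compounds; should the adduct prove antipodal, the (S,S) ligand is used.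

## Route

Step 1
Reactants: 1 geranyl acetate
Product: 2 (2E)-5-(3,3-dimethyloxiran-2-yl)-3-methylpent-2-en-1-yl acetate (racemic at the oxirane carbon)
Conditions: mCPBA (1.0 equiv), CH2Cl2, 0 °C
Reagents that add atoms: 3-chloroperoxybenzoic acid, O=C(OO)c1cccc(Cl)c1
Why: Prilezhaev epoxidation; the peracid should select the electron-rich terminal alkene because the 2,3-alkene is deactivated by the allylic acetate, and the new stereocentre is destroyed in step 2.

Step 2
Reactants: 2 epoxygeranyl acetate
Product: 3 (2E)-3-methyl-6-oxohex-2-en-1-yl acetate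
Conditions: HIO4·2H2O, THF–Et2O, 0 °C
Reagents that add atoms: none
Why: acid-assisted opening of the epoxide at its tertiary carbon and periodate (Malaprade-type) cleavage in one flask should release acetone and leave the E-allylic acetate untouched.

Step 3
Reactants: 4 methyl 3-bromo-2-oxopropanoate
Product: 6 methyl 2-oxo-3-(triphenyl-λ5-phosphanylidene)propanoate, via phosphonium bromide 5 (not isolated)
Conditions: PPh3, toluene, rt; then aq. Na2CO3, CH2Cl2, 0 °C
Reagents that add atoms: triphenylphosphine, c1ccc(cc1)P(c1ccccc1)c1ccccc1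
Why: SN2 quaternisation of the phosphine by the α-bromo ketone followed by deprotonation should give the acyl-stabilised ylide.

Step 4
Reactants: 3 aldehyde; 6 ylide
Product: 7 methyl (3E,7E)-9-acetoxy-7-methyl-2-oxonona-3,7-dienoate
Conditions: CH2Cl2, rt → 40 °C
Reagents that add atoms: none
Why: Wittig olefination with a stabilised ylide should give the E enone and is mild enough for the aldehyde and the acetate.

Step 5
Reactants: 7 keto ester; 8 (E)-1-ethoxyprop-1-ene
Product: 9 methyl (2S,3S,4R)-4-[(3E)-5-acetoxy-3-methylpent-3-en-1-yl]-2-ethoxy-3-methyl-3,4-dihydro-2H-pyran-6-carboxylate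
Conditions: Cu(OTf)2 (5 mol %), (R,R)-t-Bu-box ligand [2,2'-(propane-2,2-diyl)bis((4R)-4-tert-butyl-4,5-dihydro-1,3-oxazole), 5.5 mol %], 3 Å molecular sieves, THF, −78 → −20 °C, 8 (3 equiv)
Reagents that add atoms: none
Why: The keto ester binds divalent copper through both carbonyl oxygens in a square-planar chelate, which lowers the LUMO of the s-cis oxadiene O=C3–C2=C1. The enol ether then adds in a concerted, asynchronous [4+2] cycloaddition with inverse electron demand, its nucleophilic β-carbon (C15) bonding to C1 ahead of O–C16; the closest known reaction type is the copper bis(oxazoline)-catalysed hetero-Diels–Alder reaction of β,γ-unsaturated α-keto esters with enol ethers. The dihydropyran ring closes by cycloaddition, both new bonds forming suprafacially on each partner. C1 is set by the ligand: one tert-butyl group covers one face of the chelated oxadiene, so the enol ether should add to the open face and give 1R. C16 is set by the endo orientation of the ethoxy group, which places it cis to the C1 side chain. C15 follows from the E geometry of 8, transferred stereospecifically so that the methyl is trans to both neighbours. The step needs enantiofacial, endo and regiochemical control; the first two come from the catalyst and the third from the polarity of the partners, while the remote alkene and acetate are too electron-poor to act as dienophile and too weakly basic to displace the chelate.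

Step 6
Reactants: 9 dihydropyran adduct
Product: 10 methyl (2R,4R,5S,6S)-6-ethoxy-4-[(3E)-5-hydroxy-3-methylpent-3-en-1-yl]-5-methyloxane-2-carboxylate
Conditions: Mg turnings (10 equiv), MeOH, 0 °C → rt; then NaOMe (0.3 equiv), MeOH, rt
Reagents that add atoms: none
Why: electron-transfer conjugate reduction with Mg/MeOH is known for α-alkoxy-α,β-unsaturated esters and spares isolated trisubstituted alkenes; the methoxide medium should also cleave the acetate and equilibrate C3 (α to the ester) to the equatorial ester, cis to the C1 chain.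

Step 7
Reactants: 10 hydroxy ester
Product: 11 methyl (2R,4R,5S,6S)-4-[(3E)-5-{[tert-butyl(diphenyl)silyl]oxy}-3-methylpent-3-en-1-yl]-6-ethoxy-5-methyloxane-2-carboxylate
Conditions: TBDPSCl, imidazole, CH2Cl2, 0 °C → rt
Reagents that add atoms: tert-butyl(chloro)diphenylsilane, CC(C)(C)[Si](Cl)(c1ccccc1)c1ccccc1
Why: silylation of the primary alcohol; this ether is chosen because it should survive Grignard reagents and the aqueous acid of step 12.

Step 8
Reactants: 11 silyl ether ester
Product: 12 (2R,4R,5S,6S)-4-[(3E)-5-{[tert-butyl(diphenyl)silyl]oxy}-3-methylpent-3-en-1-yl]-6-ethoxy-N-methoxy-N,5-dimethyloxane-2-carboxamide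
Conditions: MeNH(OMe)·HCl, iPrMgCl, THF, −20 → 0 °C
Reagents that add atoms: N,O-dimethylhydroxylamine hydrochloride, CNOC.Cl
Why: Weinreb amidation of the ester by the magnesium amide; C3 is already in its thermodynamic configuration, so the basic medium cannot erode it.

Step 9
Reactants: 12 Weinreb amide; 13 5-bromopent-2-yne
Product: 15 1-[(2R,4R,5S,6S)-4-[(3E)-5-{[tert-butyl(diphenyl)silyl]oxy}-3-methylpent-3-en-1-yl]-6-ethoxy-5-methyloxan-2-yl]hex-4-yn-1-one, via pent-3-ynylmagnesium bromide 14 (not isolated)
Conditions: 13, Mg, THF, rt; then 12, THF, 0 °C; aq. NH4Cl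
Reagents that add atoms: none
Why: Weinreb ketone synthesis forms C4–C5; the chelated tetrahedral intermediate should prevent over-addition and protect C3 from enolisation until work-up.

Step 10
Reactants: 15 alkynyl ketone
Product: 16 (2S)-2-[(2R,4R,5S,6S)-4-[(3E)-5-{[tert-butyl(diphenyl)silyl]oxy}-3-methylpent-3-en-1-yl]-6-ethoxy-5-methyloxan-2-yl]hept-5-yn-2-ol
Conditions: MeMgBr (3 equiv, Et2O solution), CH2Cl2, −78 °C
Reagents that add atoms: methylmagnesium bromide, C[Mg]Br
Why: Cram-chelate addition to an α-alkoxy ketone: magnesium should bridge the ketone oxygen and the ring oxygen on C3, and methyl then attacks the face syn to the C3 hydrogen and away from ring carbon C2, which gives 4S.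

Step 11
Reactants: 16 alkynyl carbinol
Product: 18 (2S,5E)-2-[(2R,4R,5S,6S)-4-[(3E)-5-{[tert-butyl(diphenyl)silyl]oxy}-3-methylpent-3-en-1-yl]-6-ethoxy-5-methyloxan-2-yl]-6-iodohept-5-en-2-ol, via alkenylzirconocene 17 (not isolated)
Conditions: Cp2Zr(H)Cl (3 equiv), THF, rt → 40 °C; then I2, THF, 0 °C
Reagents that add atoms: iodine, I-I
Why: syn-hydrozirconation of a 2-alkyne with excess hydride should equilibrate zirconium onto the less hindered, methyl-bearing carbon C8, and iodinolysis with retention gives the E-iodoalkene; one equivalent is consumed by the C4 hydroxyl and the minor C7-iodo regioisomer is to be removed by chromatography.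

Step 12
Reactants: 18 iodoalkenyl acetal
Product: 19 (3S,4R,6R)-4-[(3E)-5-{[tert-butyl(diphenyl)silyl]oxy}-3-methylpent-3-en-1-yl]-6-[(2S,5E)-2-hydroxy-6-iodohept-5-en-2-yl]-3-methyloxan-2-one
Conditions: CrO3, H2SO4, H2O, acetone, 0 °C
Reagents that add atoms: water, O
Why: acid hydrolysis of the 2-deoxyglycoside-type acetal to the lactol and its oxidation by hexavalent chromium in the same flask; the tertiary alcohol, silyl ether, iodoalkene and alkene should tolerate this, the all-equatorial ring disfavours an internal acetal with the C4 hydroxyl, and C15 stays in its equatorial configuration.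

Step 13
Reactants: 19 silyl ether lactone
Product: 20 (3S,4R,6R)-6-[(2S,5E)-2-hydroxy-6-iodohept-5-en-2-yl]-4-[(3E)-5-hydroxy-3-methylpent-3-en-1-yl]-3-methyloxan-2-one
Conditions: Bu4NF, AcOH, THF, 0 °C → rt
Reagents that add atoms: none
Why: fluoride desilylation, buffered with acetic acid so that the lactone is not opened.

Step 14
Reactants: 20 allylic alcohol
Product: 21 (3S,4R,6R)-6-[(2S,5E)-2-hydroxy-6-iodohept-5-en-2-yl]-4-{2-[(2S,3S)-3-(hydroxymethyl)-2-methyloxiran-2-yl]ethyl}-3-methyloxan-2-one
Conditions: Ti(OiPr)4 (20 mol %), L-(+)-diethyl tartrate (24 mol %), t-BuOOH, 4 Å molecular sieves, CH2Cl2, −20 °C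
Reagents that add atoms: tert-butyl hydroperoxide, CC(C)(C)OO
Why: Sharpless asymmetric epoxidation; with L-(+)-tartrate an E-trisubstituted primary allylic alcohol of the geraniol type should give the (2S,3S)-epoxy alcohol, here 11S,12S, under reagent control, and the iodoalkene and the non-allylic tertiary alcohol are not substrates.

Step 15
Reactants: 21 epoxy alcohol
Product: 22 (2R,3S)-3-(2-{(3S,4R,6R)-6-[(2S,5E)-2-hydroxy-6-iodohept-5-en-2-yl]-3-methyl-2-oxooxan-4-yl}ethyl)-3-methyloxirane-2-carbaldehyde
Conditions: PhI(OAc)2, TEMPO (10 mol %), CH2Cl2, rt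
Reagents that add atoms: none
Why: oxoammonium oxidation is selective for the primary alcohol and should leave the tertiary alcohol and the epoxide; the descriptor at C11 changes only because the CIP priorities change.

Step 16
Reactants: 22 epoxy aldehyde
Product: 23 (3S,4R,6R)-4-{2-[(2S,3S)-3-ethenyl-2-methyloxiran-2-yl]ethyl}-6-[(2S,5E)-2-hydroxy-6-iodohept-5-en-2-yl]-3-methyloxan-2-one
Conditions: Ph3PCH3Br (1.5 equiv), KN(SiMe3)2 (1.4 equiv), THF, 0 °C; then 22, −78 → 0 °C
Reagents that add atoms: methyltriphenylphosphonium bromide, C[P+](c1ccccc1)(c1ccccc1)c1ccccc1.[Br-]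
Why: Wittig methylenation supplies C9; the aldehyde is far more electrophilic than the lactone and the base is kept substoichiometric to the salt so that C15 is not enolised.

Step 17
Reactants: 23 vinyl epoxide
Product: 25 (1R,3R,4S,7E,11S,12S,15S)-11,12-epoxy-4-hydroxycembr-7-en-16,3-olide, via B-alkyl-9-borabicyclononane 24 (not isolated)
Conditions: 9-BBN (1.5 equiv), THF, 0 °C → rt; then slow addition to Pd(dppf)Cl2 (10 mol %), AsPh3, Cs2CO3, DMF–THF–H2O, rt, final concentration about 1 mM
Reagents that add atoms: none
Why: anti-Markovnikov hydroboration of the terminal alkene followed by intramolecular B-alkyl Suzuki–Miyaura coupling (divalent palladium precatalyst reduced to zerovalent palladium, oxidative addition to C8–I, transmetalation, reductive elimination) should close the 14-membered ring at C8–C9 with retention of the E geometry.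

Step 18
Reactants: 25 7,8-ene epoxy lactone
Product: 26 (1R,3R,4S,6E,8S,11S,12S,15S)-11,12-epoxy-8-hydroperoxy-4-hydroxycembr-6-en-16,3-olide
Conditions: O2, visible light, tetraphenylporphyrin (cat.), CH2Cl2, −20 °C
Reagents that add atoms: dioxygen, O=O
Why: Schenck ene reaction of singlet oxygen: oxygen bonds to C8 while a C6 hydrogen is transferred suprafacially, giving the E-6,7-alkene; the C8 configuration rests on attack at the exposed face of the ring alkene, and nothing else in 25 reacts with singlet oxygen.

## Compound list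

1 | geranyl acetate, (2E)-3,7-dimethylocta-2,6-dien-1-yl acetate | CC(C)=CCC/C(C)=C/COC(C)=O | starting material
2 | (2E)-5-(3,3-dimethyloxiran-2-yl)-3-methylpent-2-en-1-yl acetate, racemic | CC1(C)OC1CC/C(C)=C/COC(C)=O | intermediate
3 | (2E)-3-methyl-6-oxohex-2-en-1-yl acetate | O=CCC/C(C)=C/COC(C)=O | intermediate
4 | methyl 3-bromo-2-oxopropanoate | COC(=O)C(=O)CBr | starting material
5 | (3-methoxy-2,3-dioxopropyl)triphenylphosphonium bromide | COC(=O)C(=O)C[P+](c1ccccc1)(c1ccccc1)c1ccccc1.[Br-] | intermediate
6 | methyl 2-oxo-3-(triphenyl-λ5-phosphanylidene)propanoate | COC(=O)C(=O)C=P(c1ccccc1)(c1ccccc1)c1ccccc1 | intermediate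
7 | methyl (3E,7E)-9-acetoxy-7-methyl-2-oxonona-3,7-dienoate | COC(=O)C(=O)/C=C/CC/C(C)=C/COC(C)=O | intermediate
8 | (E)-1-ethoxyprop-1-ene | CCO/C=C/C | starting material
9 | methyl (2S,3S,4R)-4-[(3E)-5-acetoxy-3-methylpent-3-en-1-yl]-2-ethoxy-3-methyl-3,4-dihydro-2H-pyran-6-carboxylate | C[C@@H]1[C@@H](OCC)OC(C(=O)OC)=C[C@H]1CC/C(C)=C/COC(C)=O | intermediate
10 | methyl (2R,4R,5S,6S)-6-ethoxy-4-[(3E)-5-hydroxy-3-methylpent-3-en-1-yl]-5-methyloxane-2-carboxylate | C[C@@H]1[C@@H](OCC)O[C@@H](C(=O)OC)C[C@H]1CC/C(C)=C/CO | intermediate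
11 | methyl (2R,4R,5S,6S)-4-[(3E)-5-{[tert-butyl(diphenyl)silyl]oxy}-3-methylpent-3-en-1-yl]-6-ethoxy-5-methyloxane-2-carboxylate | C[C@@H]1[C@@H](OCC)O[C@@H](C(=O)OC)C[C@H]1CC/C(C)=C/CO[Si](c1ccccc1)(c1ccccc1)C(C)(C)C | intermediate
12 | (2R,4R,5S,6S)-4-[(3E)-5-{[tert-butyl(diphenyl)silyl]oxy}-3-methylpent-3-en-1-yl]-6-ethoxy-N-methoxy-N,5-dimethyloxane-2-carboxamide | C[C@@H]1[C@@H](OCC)O[C@@H](C(=O)N(C)OC)C[C@H]1CC/C(C)=C/CO[Si](c1ccccc1)(c1ccccc1)C(C)(C)C | intermediate
13 | 5-bromopent-2-yne | CC#CCCBr | starting material
14 | pent-3-ynylmagnesium bromide | CC#CCC[Mg]Br | intermediate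
15 | 1-[(2R,4R,5S,6S)-4-[(3E)-5-{[tert-butyl(diphenyl)silyl]oxy}-3-methylpent-3-en-1-yl]-6-ethoxy-5-methyloxan-2-yl]hex-4-yn-1-one | C[C@@H]1[C@@H](OCC)O[C@@H](C(=O)CCC#CC)C[C@H]1CC/C(C)=C/CO[Si](c1ccccc1)(c1ccccc1)C(C)(C)C | intermediate
16 | (2S)-2-[(2R,4R,5S,6S)-4-[(3E)-5-{[tert-butyl(diphenyl)silyl]oxy}-3-methylpent-3-en-1-yl]-6-ethoxy-5-methyloxan-2-yl]hept-5-yn-2-ol | C[C@@H]1[C@@H](OCC)O[C@@H]([C@@](C)(O)CCC#CC)C[C@H]1CC/C(C)=C/CO[Si](c1ccccc1)(c1ccccc1)C(C)(C)C | intermediate
17 | C8 chlorozirconocene alkenyl derivative of 16 (E; zirconium trans to C6), the C4 oxygen bound as chlorozirconocene alkoxide | C[C@@H]1[C@@H](OCC)O[C@@H]([C@@](C)(O[Zr](Cl)(C2C=CC=C2)C2C=CC=C2)CC/C=C(\C)[Zr](Cl)(C2C=CC=C2)C2C=CC=C2)C[C@H]1CC/C(C)=C/CO[Si](c1ccccc1)(c1ccccc1)C(C)(C)C | intermediate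
18 | (2S,5E)-2-[(2R,4R,5S,6S)-4-[(3E)-5-{[tert-butyl(diphenyl)silyl]oxy}-3-methylpent-3-en-1-yl]-6-ethoxy-5-methyloxan-2-yl]-6-iodohept-5-en-2-ol | C[C@@H]1[C@@H](OCC)O[C@@H]([C@@](C)(O)CC/C=C(\C)I)C[C@H]1CC/C(C)=C/CO[Si](c1ccccc1)(c1ccccc1)C(C)(C)C | intermediate
19 | (3S,4R,6R)-4-[(3E)-5-{[tert-butyl(diphenyl)silyl]oxy}-3-methylpent-3-en-1-yl]-6-[(2S,5E)-2-hydroxy-6-iodohept-5-en-2-yl]-3-methyloxan-2-one | C[C@@H]1C(=O)O[C@@H]([C@@](C)(O)CC/C=C(\C)I)C[C@H]1CC/C(C)=C/CO[Si](c1ccccc1)(c1ccccc1)C(C)(C)C | intermediate
20 | (3S,4R,6R)-6-[(2S,5E)-2-hydroxy-6-iodohept-5-en-2-yl]-4-[(3E)-5-hydroxy-3-methylpent-3-en-1-yl]-3-methyloxan-2-one | C[C@@H]1C(=O)O[C@@H]([C@@](C)(O)CC/C=C(\C)I)C[C@H]1CC/C(C)=C/CO | intermediate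
21 | (3S,4R,6R)-6-[(2S,5E)-2-hydroxy-6-iodohept-5-en-2-yl]-4-{2-[(2S,3S)-3-(hydroxymethyl)-2-methyloxiran-2-yl]ethyl}-3-methyloxan-2-one | C[C@@H]1C(=O)O[C@@H]([C@@](C)(O)CC/C=C(\C)I)C[C@H]1CC[C@]2(C)O[C@H]2CO | intermediate
22 | (2R,3S)-3-(2-{(3S,4R,6R)-6-[(2S,5E)-2-hydroxy-6-iodohept-5-en-2-yl]-3-methyl-2-oxooxan-4-yl}ethyl)-3-methyloxirane-2-carbaldehyde | C[C@@H]1C(=O)O[C@@H]([C@@](C)(O)CC/C=C(\C)I)C[C@H]1CC[C@]2(C)O[C@H]2C=O | intermediate
23 | (3S,4R,6R)-4-{2-[(2S,3S)-3-ethenyl-2-methyloxiran-2-yl]ethyl}-6-[(2S,5E)-2-hydroxy-6-iodohept-5-en-2-yl]-3-methyloxan-2-one | C[C@@H]1C(=O)O[C@@H]([C@@](C)(O)CC/C=C(\C)I)C[C@H]1CC[C@]2(C)O[C@H]2C=C | intermediate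
24 | 9-{2-[(2S,3S)-3-(2-{(3S,4R,6R)-6-[(2S,5E)-2-hydroxy-6-iodohept-5-en-2-yl]-3-methyl-2-oxooxan-4-yl}ethyl)-3-methyloxiran-2-yl]ethyl}-9-borabicyclo[3.3.1]nonane | C[C@@H]1C(=O)O[C@@H]([C@@](C)(O)CC/C=C(\C)I)C[C@H]1CC[C@]2(C)O[C@H]2CCB2C3CCCC2CCC3 | intermediate
25 | (1R,3R,4S,7E,11S,12S,15S)-11,12-epoxy-4-hydroxycembr-7-en-16,3-olide | C[C@@H]1C(=O)O[C@@H]2C[C@H]1CC[C@]1(C)O[C@H]1CC/C(C)=C/CC[C@]2(C)O | intermediate
26 | (1R,3R,4S,6E,8S,11S,12S,15S)-11,12-epoxy-8-hydroperoxy-4-hydroxycembr-6-en-16,3-olide | C[C@@H]1C(=O)O[C@@H]2C[C@H]1CC[C@]1(C)O[C@H]1CC[C@](C)(OO)/C=C/C[C@]2(C)O | target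

## Step count and uncertain steps

Total: 18 steps. Longest linear sequence: 17 steps from geranyl acetate (steps 1, 2 and 4 to 18); step 3 is a one-step side branch.

**Step 5 (key step).** The β-methyl group of the enol ether may slow the cycloaddition and erode endo and facial selectivity, and the Lewis acid may oligomerise the enol ether before it is consumed. The fallback sets out from 7 and builds the same two bonds stepwise under enamine catalysis. Propanal and a chiral 2-(diarylmethyl)pyrrolidine on silica gel in CH2Cl2 should give, by Michael addition and hemiacetalisation, the lactol methyl (3S,4R)-4-[(3E)-5-acetoxy-3-methylpent-3-en-1-yl]-2-hydroxy-3-methyl-3,4-dihydro-2H-pyran-6-carboxylate F1. Anomeric O-ethylation (EtI, Ag2O) then returns to the route at 9; a C16 epimer formed alongside is harmless because C16 becomes the carbonyl in step 12.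

**Step 6.** Electron transfer to the captodative alkene may be slow, so that reduction stalls or is overtaken by cleavage of the allylic or C3 oxygen. The fallback sets out from 9 and moves the reduction to a more electrophilic enone. Amidation (MeNH(OMe)·HCl, iPrMgCl) would give (2S,3S,4R)-2-ethoxy-4-[(3E)-5-hydroxy-3-methylpent-3-en-1-yl]-N-methoxy-N,3-dimethyl-3,4-dihydro-2H-pyran-6-carboxamide F2. Silylation would give its tert-butyldiphenylsilyl ether F3, and the Grignard reagent 14 would give the enone 1-[(2S,3S,4R)-4-[(3E)-5-{[tert-butyl(diphenyl)silyl]oxy}-3-methylpent-3-en-1-yl]-2-ethoxy-3-methyl-3,4-dihydro-2H-pyran-6-yl]hex-4-yn-1-one F4. Conjugate reduction with [(Ph3P)CuH]6 (monovalent copper hydride) and equilibration with DBU return to the route at 15.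

**Step 10.** The chelating oxygen is an acetal oxygen of reduced basicity, so non-chelated (Felkin–Anh) addition may compete and give the C4 epimer. If that course dominates, the fallback sets out from 12 and reverses the order of the two nucleophiles. MeMgBr would give the methyl ketone 1-[(2R,4R,5S,6S)-4-[(3E)-5-{[tert-butyl(diphenyl)silyl]oxy}-3-methylpent-3-en-1-yl]-6-ethoxy-5-methyloxan-2-yl]ethan-1-one F5. Adding the Grignard reagent 14 in THF at −78 °C, where the same non-chelated preference now delivers 4S, returns to the route at 16.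

**Step 17.** Hydride may be transferred from boron to the vinyl epoxide with ring opening, the borate may cyclise onto the epoxide before transmetalation, and the aqueous base may open the lactone; oligomerisation competes at any concentration above high dilution. The fallback sets out from 22 and closes the ring between two sp2 carbons. Takai–Utimoto olefination (CrCl2, Cl2CHBpin, LiI, THF) would give the alkenylboronate (3S,4R,6R)-6-[(2S,5E)-2-hydroxy-6-iodohept-5-en-2-yl]-3-methyl-4-(2-{(2S,3S)-2-methyl-3-[(E)-2-(4,4,5,5-tetramethyl-1,3,2-dioxaborolan-2-yl)ethenyl]oxiran-2-yl}ethyl)oxan-2-one F6. Intramolecular Suzuki–Miyaura coupling (Pd(PPh3)4, zerovalent palladium, Cs2CO3, THF–H2O, high dilution) would give the diene (1R,3R,4S,7E,9E,11S,12S,15S)-11,12-epoxy-4-hydroxycembra-7,9-dien-16,3-olide F7. Diimide (2-nitrobenzenesulfonylhydrazide, Et3N), which reduces a disubstituted alkene much faster than a trisubstituted one, would saturate C9–C10 and return to the route at 25.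

**Step 18.** Hydrogen abstraction from the C19 methyl (giving the secondary C7 hydroperoxide) and attack on the other face of the ring alkene (giving the C8 epimer) are both likely to compete; the product may also fragment by Hock-type cleavage on handling. The fallback sets out from 25 and replaces the concerted ene reaction by an ionic sequence with fixed regiochemistry and the opposite facial outcome.
- Bromohydroperoxidation (1,3-dibromo-5,5-dimethylhydantoin, anhydrous H2O2, Et2O, −40 °C) should open the bromonium ion at the tertiary carbon with anti addition and give (1R,3R,4S,7R,8S,11S,12S,15S)-7-bromo-11,12-epoxy-8-hydroperoxy-4-hydroxycembran-16,3-olide F8.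
- Silylation (Et3SiCl, imidazole) would give the triethylsilyl peroxide F9.
- DBU would eliminate HBr toward C6 only, since C8 carries no hydrogen, giving (1R,3R,4S,6E,8S,11S,12S,15S)-11,12-epoxy-4-hydroxy-8-(triethylsilylperoxy)cembr-6-en-16,3-olide F10.
- Bu4NF/AcOH returns to the route at 26.

Because the peroxide oxygen enters anti to the bromonium ion, the face that gives the wrong epimer in the ene reaction gives the right one here.

## Further compounds

F1 | step 5 | methyl (3S,4R)-4-[(3E)-5-acetoxy-3-methylpent-3-en-1-yl]-2-hydroxy-3-methyl-3,4-dihydro-2H-pyran-6-carboxylate (anomeric mixture) | C[C@@H]1C(O)OC(C(=O)OC)=C[C@H]1CC/C(C)=C/COC(C)=O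
F2 | step 6 | (2S,3S,4R)-2-ethoxy-4-[(3E)-5-hydroxy-3-methylpent-3-en-1-yl]-N-methoxy-N,3-dimethyl-3,4-dihydro-2H-pyran-6-carboxamide | C[C@@H]1[C@@H](OCC)OC(C(=O)N(C)OC)=C[C@H]1CC/C(C)=C/CO
F3 | step 6 | (2S,3S,4R)-4-[(3E)-5-{[tert-butyl(diphenyl)silyl]oxy}-3-methylpent-3-en-1-yl]-2-ethoxy-N-methoxy-N,3-dimethyl-3,4-dihydro-2H-pyran-6-carboxamide | C[C@@H]1[C@@H](OCC)OC(C(=O)N(C)OC)=C[C@H]1CC/C(C)=C/CO[Si](c1ccccc1)(c1ccccc1)C(C)(C)C
F4 | step 6 | 1-[(2S,3S,4R)-4-[(3E)-5-{[tert-butyl(diphenyl)silyl]oxy}-3-methylpent-3-en-1-yl]-2-ethoxy-3-methyl-3,4-dihydro-2H-pyran-6-yl]hex-4-yn-1-one | C[C@@H]1[C@@H](OCC)OC(C(=O)CCC#CC)=C[C@H]1CC/C(C)=C/CO[Si](c1ccccc1)(c1ccccc1)C(C)(C)C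
F5 | step 10 | 1-[(2R,4R,5S,6S)-4-[(3E)-5-{[tert-butyl(diphenyl)silyl]oxy}-3-methylpent-3-en-1-yl]-6-ethoxy-5-methyloxan-2-yl]ethan-1-one | C[C@@H]1[C@@H](OCC)O[C@@H](C(C)=O)C[C@H]1CC/C(C)=C/CO[Si](c1ccccc1)(c1ccccc1)C(C)(C)C
F6 | step 17 | (3S,4R,6R)-6-[(2S,5E)-2-hydroxy-6-iodohept-5-en-2-yl]-3-methyl-4-(2-{(2S,3S)-2-methyl-3-[(E)-2-(4,4,5,5-tetramethyl-1,3,2-dioxaborolan-2-yl)ethenyl]oxiran-2-yl}ethyl)oxan-2-one | C[C@@H]1C(=O)O[C@@H]([C@@](C)(O)CC/C=C(\C)I)C[C@H]1CC[C@]2(C)O[C@H]2/C=C/B2OC(C)(C)C(C)(C)O2
F7 | step 17 | (1R,3R,4S,7E,9E,11S,12S,15S)-11,12-epoxy-4-hydroxycembra-7,9-dien-16,3-olide | C[C@@H]1C(=O)O[C@@H]2C[C@H]1CC[C@]1(C)O[C@H]1/C=C/C(C)=C/CC[C@]2(C)O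
F8 | step 18 | (1R,3R,4S,7R,8S,11S,12S,15S)-7-bromo-11,12-epoxy-8-hydroperoxy-4-hydroxycembran-16,3-olide | C[C@@H]1C(=O)O[C@@H]2C[C@H]1CC[C@]1(C)O[C@H]1CC[C@](C)(OO)[C@H](Br)CC[C@]2(C)O
F9 | step 18 | (1R,3R,4S,7R,8S,11S,12S,15S)-7-bromo-11,12-epoxy-4-hydroxy-8-(triethylsilylperoxy)cembran-16,3-olide | C[C@@H]1C(=O)O[C@@H]2C[C@H]1CC[C@]1(C)O[C@H]1CC[C@](C)(OO[Si](CC)(CC)CC)[C@H](Br)CC[C@]2(C)O
F10 | step 18 | (1R,3R,4S,6E,8S,11S,12S,15S)-11,12-epoxy-4-hydroxy-8-(triethylsilylperoxy)cembr-6-en-16,3-olide | C[C@@H]1C(=O)O[C@@H]2C[C@H]1CC[C@]1(C)O[C@H]1CC[C@](C)(OO[Si](CC)(CC)CC)/C=C/C[C@]2(C)O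
A1 | alternative 1 | 16-membered allyl vinyl ether: 3-methylidene-2-oxa ring with 15E and 7E alkenes, (11S,12S)-epoxide and (4S)-triethylsilyloxy group | C=C1OC/C(C)=C/CC[C@]2(C)O[C@H]2CC/C(C)=C/CC[C@]1(C)O[Si](CC)(CC)CC
A2 | alternative 1 | 14-membered C3 ketone with C1 isopropenyl group, (11S,12S)-epoxide, 7E alkene and C4 triethylsilyl ether | CC(=C)[C@@H]1CC[C@]2(C)O[C@H]2CC/C(C)=C/CC[C@](C)(O[Si](CC)(CC)CC)C(=O)C1
A3 | alternative 2 | (1R,3S,4S,7E,11S,12S,15S)-3,4:11,12-diepoxycembr-7-en-16-oic acid | C[C@H](C(=O)O)[C@H]1C[C@@H]2O[C@@]2(C)CC/C=C(\C)CC[C@@H]2O[C@@]2(C)CC1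
A4 | alternative 2 | (1R,3R,4S,7E,11S,12S,15S)-11,12-epoxy-4-hydroxycembr-7-en-16,3-olide | C[C@@H]1C(=O)O[C@@H]2C[C@H]1CC[C@]1(C)O[C@H]1CC/C(C)=C/CC[C@]2(C)O
A5 | alternative 3 | (3S,4R,6R)-3-methyl-6-[(2S)-2-methyloxiran-2-yl]-4-(2-{(2S,3S)-2-methyl-3-[(3E)-3-methyl-5-(phenylsulfonyl)pent-3-en-1-yl]oxiran-2-yl}ethyl)oxan-2-one | C[C@@H]1C(=O)O[C@@H]([C@]2(C)CO2)C[C@H]1CC[C@]1(C)O[C@H]1CC/C(C)=C/CS(=O)(=O)c1ccccc1
A6 | alternative 3 | (1R,3R,4S,7E,11S,12S,15S)-11,12-epoxy-4-hydroxy-6-(phenylsulfonyl)cembr-7-en-16,3-olide (C6 unassigned) | C[C@@H]1C(=O)O[C@@H]2C[C@H]1CC[C@]1(C)O[C@H]1CC/C(C)=C/C(S(=O)(=O)c1ccccc1)C[C@]2(C)O
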